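The last C–C bond is C12–C13. A B-alkyl Suzuki–Miyaura coupling joins a C9-vinyl decalin to a 2-triflyloxyalkene that already holds C13–C16 and the butenolide (ring C, closed by ring-closing metathesis; C14/C15 from L-tartrate, C16 from an enone reduction).
The 8α- and 6α-hydroxyls go back to a Δ7 alkene (C6 allylic oxidation, α-face enone epoxidation, SmI2 opening, electron-transfer reduction). C17 and the Δ7 alkene go back to a C8 ketone flanked by a C11 ester.
Structural feature used: trans-fused rings A and B carry the contiguous centres C4 (quaternary, equatorial C18H2–O, axial C19H3), C5 (α-H), C10 (β-CH3) and C9. This array is the chair–chair fold of an open chain with a C3–C4 oxirane whose CH2O group is trans to the chain, an E C5=C10 alkene and a C8/C9/C11 β-keto ester.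
Key disconnection: C4–C5 and C9–C10 are made in one Lewis-acid cascade, ring A first and ring B directly after it. The C3 hydroxyl left by the oxirane is deleted later.
The cyclisation substrate comes from geranyl acetate (E-selective allylic oxidation, then Sharpless epoxidation as the only source of absolute configuration for rings A and B) and the dianion of methyl acetoacetate.

Key step: step 7

Remark on numbering: decalin C1–C10 as in labdanes. C17 = CH3 on C8, C18 = 4α-CH2O, C19 = 4β-CH3, C20 = 10β-CH3. The side chain is counted outward from C9 as C11–C16 (C13 bears the exocyclic methylene, C16 is the lactone CH–O). In this numbering the target is 4R,5R,6S,8R,9R,10S,14S,15R,16R.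

**Fragment 1 (decalin)**

Step 1
Reactants: 1 geranyl acetate
Product: 2 (2E,6E)-8-hydroxy-3,7-dimethylocta-2,6-dien-1-yl acetate
Conditions: SeO2 (cat.), t-BuOOH, salicylic acid (cat.), CH2Cl2, rt
Reagents that add atoms: tert-butyl hydroperoxide, CC(C)(C)OO (oxygen passed on through SeO2)
Why: Riley allylic oxidation (ene reaction, then [2,3]-shift) should attack the electron-richer terminal alkene, the one next to the acetate being deactivated, and it oxidises the methyl group trans to the chain, which fixes the E geometry that later becomes the equatorial C18.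

Step 2
Reactants: 2 (2E,6E)-8-hydroxygeranyl acetate; 3 diethyl L-(+)-tartrate (chiral ligand, substoichiometric, not incorporated)
Product: 4 (2E)-5-[(2S,3S)-3-(hydroxymethyl)-3-methyloxiran-2-yl]-3-methylpent-2-en-1-yl acetate
Conditions: Ti(OiPr)4 (cat.), 3 (cat.), t-BuOOH (decane), 4 Å MS, CH2Cl2, −20 °C
Reagents that add atoms: tert-butyl hydroperoxide, CC(C)(C)OO
Why: Sharpless asymmetric epoxidation touches only the alkene of the allylic alcohol, and the titanium complex of (R,R)-tartrate should give the (2S,3S)-oxirane (3S,4S in the numbering used here), as it does for E-2-methylalk-2-en-1-ols in general.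

Step 3
Reactants: 4 epoxy alcohol
Product: 5 (2E)-5-[(2S,3S)-3-(benzyloxymethyl)-3-methyloxiran-2-yl]-3-methylpent-2-en-1-yl acetate
Conditions: BnBr, Ag2O, n-Bu4NI (cat.), CH2Cl2, rt, dark
Reagents that add atoms: benzyl bromide, BrCc1ccccc1
Why: Silver-oxide-promoted Williamson-type benzylation runs without a free alkoxide, so acetate transfer to the primary hydroxyl and Payne rearrangement, both to be expected with NaH, are avoided and the oxirane centres stay untouched.

Step 4
Reactants: 5 benzyl ether acetate
Product: 6 (2E)-5-[(2S,3S)-3-(benzyloxymethyl)-3-methyloxiran-2-yl]-3-methylpent-2-en-1-ol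
Conditions: K2CO3 (cat.), MeOH, 0 °C → rt
Reagents that add atoms: none
Why: Base-catalysed transesterification removes the acetate, while the oxirane and the benzyl ether are inert to carbonate in methanol.

Step 5
Reactants: 6 allylic alcohol
Product: 8 (2S,3S)-2-(benzyloxymethyl)-3-[(3E)-5-bromo-3-methylpent-3-en-1-yl]-2-methyloxirane, via allylic mesylate 7 (not isolated)
Conditions: MsCl, Et3N, CH2Cl2, −40 °C; then LiBr, THF, −40 → 0 °C
Reagents that add atoms: lithium bromide, [Li+].[Br-]; methanesulfonyl chloride, CS(=O)(=O)Cl (its atoms stay only in 7)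
Why: Mesylation followed by SN2 displacement with bromide at low temperature converts the allylic alcohol without allylic transposition or loss of E geometry, and a trisubstituted oxirane is not opened by LiBr at or below 0 °C.

Step 6
Reactants: 8 epoxy allylic bromide; 9 methyl acetoacetate
Product: 11 methyl (6E)-9-[(2S,3S)-3-(benzyloxymethyl)-3-methyloxiran-2-yl]-7-methyl-3-oxonon-6-enoate, via acetoacetate dianion 10 (not isolated)
Conditions: 9, NaH, THF, 0 °C; n-BuLi, 0 °C; then 8, 0 °C
Reagents that add atoms: none
Why: Dianion alkylation takes place at the more reactive terminal carbanion by SN2 attack on the allylic bromide (C6–C7 bond), faster than any attack on the hindered oxirane.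

Step 7
Reactants: 11 epoxy-ene β-keto ester
Product: 13 3β-hydroxy-18-benzyloxy-8-oxo trans-decalin C11 methyl ester (4α-CH2OBn 4β-CH3 5α-H 9α-H 10β-CH3), via dichloroaluminium enolate chelate 12 (not isolated)
Conditions: MeAlCl2 (3 equiv, hexanes), CH2Cl2 (high dilution), −78 °C, then −78 → −20 °C
Reagents that add atoms: none
Why: The first equivalent of MeAlCl2 turns the β-keto ester into its chelated dichloroaluminium enolate 12 and a further equivalent binds the oxirane oxygen, so the C4–O bond ionises at the tertiary carbon while C5 of the C5=C10 alkene attacks C4 from the rear and the developing tertiary C10 cation is taken up by enolate carbon C9; the closest known reaction type is the Lewis-acid epoxy-polyene cyclisation ended by a β-keto ester or enol derivative. Ring A closes 6-endo with respect to both the oxirane (C3–C4 stays in the ring) and the alkene, ring B closes 6-endo with the C8=C9 enolate bond inside the new ring, and both pass through chair folds. C4 is set by inversion at the oxirane carbon, which places the CH2OBn group that was trans to the chain equatorial (α, C18) and the methyl axial (β, C19), while C3 keeps its C–O bond and becomes the equatorial 3β-carbinol. C5 (α-H) and C10 (β-CH3) follow from anti addition across the E alkene in the chair fold whose face the oxirane dictates, and C9 ends with the ester equatorial (β) because it can epimerise through the enol to this more stable arrangement. The step needs opening at C4 rather than C3, which the tertiary against secondary cation character secures despite the inductive pull of the ether oxygen. It also needs C- rather than O-capture at C10, which is secured by tying both carbonyl oxygens to aluminium and by the reversibility of tertiary enol ether formation on warming.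

Step 8
Reactants: 13 hydroxy β-keto ester
Product: 14 3β-O-(imidazol-1-ylthiocarbonyl) derivative of 13
Conditions: 1,1'-thiocarbonyldiimidazole, DMAP (cat.), ClCH2CH2Cl, 80 °C
Reagents that add atoms: 1,1'-thiocarbonyldiimidazole, S=C(n1ccnc1)n1ccnc1
Why: Thioacyl transfer needs no strong base, unlike xanthate formation with NaH/CS2/MeI, so the acidic β-keto ester is not alkylated and any enol thiocarbamate should revert on work-up (first half of the Barton–McCombie deoxygenation).

Step 9
Reactants: 14 thiocarbonylimidazolide
Product: 15 18-benzyloxy-8-oxo trans-decalin C11 methyl ester (C3 = CH2)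
Conditions: n-Bu3SnH, AIBN (cat.), toluene, 110 °C
Reagents that add atoms: none
Why: In the Barton–McCombie deoxygenation the stannyl radical adds to C=S, the secondary C3 radical is released and takes hydrogen from the stannane; ketone, ester and benzyl ether are inert and only the surplus stereocentre C3 is deleted.

Step 10
Reactants: 15 benzyl ether
Product: 16 18-hydroxy-8-oxo trans-decalin C11 methyl ester
Conditions: H2 (1 atm), Pd/C, EtOAc, rt
Reagents that add atoms: none
Why: Hydrogenolysis is done at this alkene-free stage because the benzyl ether would be at risk in the later chromium oxidation and could not be removed next to the alkenes of the target.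

Step 11
Reactants: 16 primary alcohol
Product: 17 18-(tert-butyldimethylsilyloxy)-8-oxo trans-decalin C11 methyl ester
Conditions: TBSCl, imidazole, DMF, rt
Reagents that add atoms: tert-butyldimethylsilyl chloride, CC(C)(C)[Si](C)(C)Cl
Why: Imidazole-mediated silylation protects the neopentyl primary hydroxyl with a group that survives bases, hydrides, oxidants and SmI2 and falls off with mild acid at the end.

Step 12
Reactants: 17 β-keto ester
Product: 19 Δ8(9) enol triflate (8-triflyloxy-8-ene C11 methyl ester with 18-OTBS), via sodium enolate 18 (not isolated)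
Conditions: NaH, Et2O, 0 °C → rt; then Tf2O, −78 → 0 °C
Reagents that add atoms: trifluoromethanesulfonic anhydride, O=S(=O)(OS(=O)(=O)C(F)(F)F)C(F)(F)F
Why: O-sulfonylation of the stabilised enolate, the only one formed because C9–H is by far the most acidic, gives the cyclic β-triflyloxy enoate; the C9 centre is given up here on purpose and is set again in step 14.

Step 13
Reactants: 19 enol triflate
Product: 20 8-methyl Δ8(9) conjugated C11 methyl ester (18-OTBS)
Conditions: MeMgBr, Fe(acac)3 (cat.), THF/NMP, −30 → 0 °C
Reagents that add atoms: methylmagnesium bromide, C[Mg]Br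
Why: Iron-catalysed Kumada-type coupling of an alkenyl triflate with MeMgBr is much faster at low temperature than Grignard addition to the hindered conjugated ester, and it installs C17.

Step 14
Reactants: 20 conjugated ester
Product: 22 Δ7 β,γ-unsaturated C11 methyl ester (9α-H 9β-CO2Me 18-OTBS), via lithium dienolate 21 (not isolated)
Conditions: LDA, DMPU, THF, −78 → −20 °C; then AcOH/THF, −78 °C
Reagents that add atoms: none
Why: LDA with DMPU should remove the axial 7α-hydrogen, which overlaps with the enoate π system and leads to the less strained transoid dienolate 21, and kinetic protonation at C9 from the α face, opposite the axial C20 methyl, gives 9α-H with an equatorial ester (deconjugative protonation of an extended enolate).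

Step 15
Reactants: 22 Δ7 ester
Product: 23 Δ7 C11 primary alcohol (18-OTBS)
Conditions: LiAlH4, Et2O, 0 °C
Reagents that add atoms: none
Why: Hydride reduction of the ester removes the acidity of C9–H before the enone is made, and neither the isolated alkene nor the silyl ether reacts.

Step 16
Reactants: 23 primary alcohol
Product: 24 Δ7 C11 pivalate (18-OTBS)
Conditions: PivCl, pyridine, DMAP (cat.), CH2Cl2, 0 °C → rt
Reagents that add atoms: pivaloyl chloride, CC(C)(C)C(=O)Cl
Why: A pivalate is chosen in this acylation because it should withstand the chromium oxidant, basic peroxide and SmI2 and can later be removed reductively beside silyl ethers.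

Step 17
Reactants: 24 Δ7 pivalate
Product: 25 7-en-6-one (11-OPiv, 18-OTBS)
Conditions: CrO3, 3,5-dimethylpyrazole, CH2Cl2, −20 °C
Reagents that add atoms: chromium trioxide, O=[Cr](=O)=O
Why: Chromium trioxide–dimethylpyrazole allylic oxidation selects the ring methylene C6 over the hindered tertiary C9–H and the C17 methyl, as is usual for Δ7 drimane-type alkenes, and ester and silyl ether are inert.

Step 18
Reactants: 25 enone
Product: 26 7α,8α-epoxy-6-ketone (11-OPiv, 18-OTBS)
Conditions: t-BuOOH, BnMe3NOH (cat.), THF, 0 °C → rt
Reagents that add atoms: tert-butyl hydroperoxide, CC(C)(C)OO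
Why: In this Weitz–Scheffer epoxidation the peroxide anion should add to C8 from the α face, because the β face is screened by the axial C20 and C19 methyls, and closure on the same face sets C8 with oxygen α and C17 β (C7 is temporary).

Step 19
Reactants: 26 epoxy ketone
Product: 27 8α-hydroxy-6-ketone (11-OPiv, 18-OTBS)
Conditions: SmI2, THF/MeOH, −90 °C
Reagents that add atoms: none
Why: Two-electron reduction of an α,β-epoxy ketone by SmI2 cleaves only the C7–O bond through the ketyl and samarium enolate, so the C8–O bond and its configuration are kept, and the non-basic medium avoids dehydration of the aldol.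

Step 20
Reactants: 27 hydroxy ketone
Product: 28 6α,8α-diol (11-OPiv, 18-OTBS)
Conditions: SmI2 (excess), H2O, THF, 0 °C → rt
Reagents that add atoms: none
Why: Electron-transfer reduction (SmI2–H2O) should give the thermodynamically preferred equatorial 6α-alcohol, since a 6β-oxygen would be syn-diaxial to both C19 and C20, whereas hydrides would attack the open α face and give the wrong 6β-epimer; without an amine additive the pivalate is not reduced.

Step 21
Reactants: 28 diol
Product: 29 6α,8α-bis(triethylsilyl) ether (11-OPiv, 18-OTBS)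
Conditions: TESOTf, 2,6-lutidine, CH2Cl2, −78 → 0 °C
Reagents that add atoms: triethylsilyl trifluoromethanesulfonate, CC[Si](CC)(CC)OS(=O)(=O)C(F)(F)F
Why: A silyl triflate with a hindered pyridine base silylates even the tertiary C8 hydroxyl, which shuts off retro-aldol and elimination pathways once C11 becomes an aldehyde.

Step 22
Reactants: 29 pivalate
Product: 30 C11 primary alcohol (6,8-bis-OTES, 18-OTBS)
Conditions: DIBAL-H, CH2Cl2, −78 → −20 °C
Reagents that add atoms: none
Why: Reductive ester cleavage frees only the C11 hydroxyl and leaves the three silyl ethers untouched.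

Step 23
Reactants: 30 primary alcohol
Product: 31 C11 aldehyde (6,8-bis-OTES, 18-OTBS)
Conditions: n-Pr4N[RuO4] (cat.), NMO, 4 Å MS, CH2Cl2, rt
Reagents that add atoms: none
Why: Ley–Griffith oxidation is neutral, stops at the aldehyde and should not epimerise C9, whose equatorial formyl group is in any case the more stable arrangement.

Step 24
Reactants: 31 aldehyde
Product: 32 C9β-vinyl decalin (C11=C12; 6,8-bis-OTES, 18-OTBS)
Conditions: Ph3PCH3Br, KHMDS, THF, 0 °C; then 31, 0 °C → rt
Reagents that add atoms: methyltriphenylphosphonium bromide, C[P+](c1ccccc1)(c1ccccc1)c1ccccc1.[Br-]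
Why: In the Wittig methylenation the unstabilised ylide adds to the aldehyde faster than it deprotonates C9, and the β-silyloxy group is a poor leaving group, so C12 is added without elimination.

**Fragment 2 (side chain)**

Step 25
Reactants: 3 diethyl L-(+)-tartrate
Product: 33 diethyl (4R,5R)-2,2-dimethyl-1,3-dioxolane-4,5-dicarboxylate
Conditions: 2,2-dimethoxypropane, p-TsOH·H2O (cat.), cyclohexane, reflux (MeOH removed)
Reagents that add atoms: 2,2-dimethoxypropane, COC(C)(C)OC
Why: Acid-catalysed transacetalisation protects the threo diol that becomes C14/C15 without touching its stereocentres, and any ethyl/methyl ester exchange is irrelevant because both esters become amides next.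

Step 26
Reactants: 33 tartrate acetonide
Product: 34 (4R,5R)-N4,N5-dimethoxy-N4,N5,2,2-tetramethyl-1,3-dioxolane-4,5-dicarboxamide
Conditions: MeNH(OMe)·HCl, i-PrMgCl, THF, −20 → 0 °C
Reagents that add atoms: N,O-dimethylhydroxylamine hydrochloride, CNOC.Cl
Why: Aminolysis of both esters by the magnesium amide gives the bis-Weinreb amide, and the trans-dioxolane is the stable isomer, so the α-centres are not at risk.

Step 27
Reactants: 34 bis-Weinreb amide
Product: 35 (4R,5R)-5-acetyl-N-methoxy-N,2,2-trimethyl-1,3-dioxolane-4-carboxamide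
Conditions: MeMgBr (1 equiv), THF, −78 → −40 °C
Reagents that add atoms: methylmagnesium bromide, C[Mg]Br
Why: In the Weinreb ketone synthesis the magnesium-chelated tetrahedral intermediate survives until the quench and its charge lowers the reactivity of the second amide, so one equivalent of Grignard reagent should stop at mono-addition.

Step 28
Reactants: 35 keto amide
Product: 37 (4R,5R)-N-methoxy-N,2,2-trimethyl-5-[1-(triflyloxy)vinyl]-1,3-dioxolane-4-carboxamide, via potassium enolate 36 (not isolated)
Conditions: KHMDS, THF, −78 °C; then PhNTf2, −78 → −20 °C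
Reagents that add atoms: N-phenylbis(trifluoromethanesulfonimide), O=S(=O)(N(c1ccccc1)S(=O)(=O)C(F)(F)F)C(F)(F)F
Why: Kinetic deprotonation by the bulky amide at −78 °C occurs at the methyl group rather than at the ring C14–H, and O-triflation gives the terminal enol triflate (C13 with its methylene) without epimerisation or β-elimination in the dioxolane.

Step 29
Reactants: 37 triflate amide
Product: 38 isopropenyl ketone (C16 = C=O) with 14,15-acetonide and C13 enol triflate
Conditions: isopropenylmagnesium bromide, THF, −78 → −20 °C; inverse quench into cold aq. citric acid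
Reagents that add atoms: isopropenylmagnesium bromide, C=C(C)[Mg]Br
Why: This is a second Weinreb ketone synthesis; alkenyl triflates are inert to Grignard reagents without a catalyst at low temperature, and the acidic inverse quench keeps the liberated hydroxylamine from adding to the enone.

Step 30
Reactants: 38 enone
Product: 39 (16R)-allylic alcohol (C16–OH syn to O15; 14,15-acetonide, C13 enol triflate)
Conditions: (R)-Me-CBS oxazaborolidine (0.5 equiv), catecholborane, toluene, −78 °C
Reagents that add atoms: none
Why: Corey–Bakshi–Shibata reduction with the isopropenyl group as the larger ketone substituent should give 16R by 1,2-reduction only, the same sense as polar Felkin–Anh attack anti to the C15–O bond (syn diol derivative), so reagent and substrate should reinforce each other.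

Step 31
Reactants: 39 allylic alcohol
Product: 40 C16 acrylate
Conditions: acryloyl chloride, i-Pr2NEt, DMAP (cat.), CH2Cl2, −78 → 0 °C
Reagents that add atoms: acryloyl chloride, C=CC(=O)Cl
Why: O-acylation proceeds with retention at C16 and brings in the lactone carbonyl and its α-carbon.

Step 32
Reactants: 40 acrylate
Product: 41 (16R)-4-methylbutenolide with 14,15-acetonide and C13 enol triflate
Conditions: second-generation Grubbs catalyst RuCl2(=CHPh)(PCy3)(H2IMes) (cat.), CH2Cl2 (dilute), 40 °C
Reagents that add atoms: none
Why: Ring-closing metathesis between the acrylate and the isopropenyl group closes the five-membered lactone (ring C) with loss of ethene, while the electron-poor 1,1-disubstituted enol triflate does not take part and C16 is untouched.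

**Union and completion**

Step 33
Reactants: 32 C9-vinyl decalin; 41 butenolide enol triflate
Product: 43 fully protected target (18-OTBS 6-OTES 8-OTES 14/15-acetonide), via B-alkyl-9-BBN borane 42 (not isolated)
Conditions: 32, 9-BBN-H, THF, rt; then 41, Pd(dppf)Cl2·CH2Cl2 (cat.), AsPh3 (cat.), Cs2CO3, DMF/H2O, rt
Reagents that add atoms: none
Why: 9-BBN-H adds boron to the terminal carbon C12 of the only alkene in 32, and the B-alkyl Suzuki–Miyaura coupling (oxidative addition of the triflate to zerovalent palladium, base-assisted transmetalation, reductive elimination) forms C12–C13 at room temperature without involving any stereocentre.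

Step 34
Reactants: 43 protected target
Product: 44 CNP0301623.1 (target)
Conditions: camphorsulfonic acid (cat.), MeOH, rt → 40 °C
Reagents that add atoms: none
Why: Acid-catalysed methanolysis cleaves the three silyl ethers and transacetalises the dioxolane in one operation, while a catalytic sulfonic acid in methanol is too weak to ionise the tertiary C8 carbinol, protonate the C13 methylene or open the butenolide.

**Compound list**

1 | geranyl acetate | CC(C)=CCC/C(C)=C/COC(C)=O | starting material
2 | (2E,6E)-8-hydroxygeranyl acetate | CC(=O)OC/C=C(\C)CC/C=C(\C)CO | intermediate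
3 | diethyl L-(+)-tartrate (2R,3R) | CCOC(=O)[C@H](O)[C@@H](O)C(=O)OCC | starting material
4 | (2S,3S)-epoxy alcohol acetate | CC(=O)OC/C=C(\C)CC[C@@H]1O[C@@]1(C)CO | intermediate
5 | benzyl ether acetate | CC(=O)OC/C=C(\C)CC[C@@H]1O[C@@]1(C)COCc1ccccc1 | intermediate
6 | epoxy allylic alcohol | OC/C=C(\C)CC[C@@H]1O[C@@]1(C)COCc1ccccc1 | intermediate
7 | allylic mesylate | CS(=O)(=O)OC/C=C(\C)CC[C@@H]1O[C@@]1(C)COCc1ccccc1 | intermediate
8 | epoxy allylic bromide | BrC/C=C(\C)CC[C@@H]1O[C@@]1(C)COCc1ccccc1 | intermediate
9 | methyl acetoacetate | COC(=O)CC(C)=O | starting material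
10 | methyl acetoacetate dianion (Na, Li) | [Na+].[Li+].COC(=O)[CH-]C(=O)[CH2-] | intermediate
11 | epoxy-ene β-keto ester (key precursor) | COC(=O)CC(=O)CC/C=C(\C)CC[C@@H]1O[C@@]1(C)COCc1ccccc1 | intermediate
12 | dichloroaluminium enolate chelate of 11 | COC(=O)/C=C(\O[Al](Cl)Cl)CC/C=C(\C)CC[C@@H]1O[C@@]1(C)COCc1ccccc1 | intermediate
13 | 3β-hydroxy-18-benzyloxy-8-oxo decalin C11 methyl ester (key product) | COC(=O)[C@@H]1[C@@]2(C)CC[C@H](O)[C@@](C)(COCc3ccccc3)[C@@H]2CCC1=O | intermediate
14 | 3β-O-thiocarbonylimidazolide | COC(=O)[C@@H]1[C@@]2(C)CC[C@H](OC(=S)n3ccnc3)[C@@](C)(COCc3ccccc3)[C@@H]2CCC1=O | intermediate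
15 | 3-deoxy benzyl ether β-keto ester | COC(=O)[C@@H]1[C@@]2(C)CCC[C@@](C)(COCc3ccccc3)[C@@H]2CCC1=O | intermediate
16 | 18-hydroxy β-keto ester | COC(=O)[C@@H]1[C@@]2(C)CCC[C@@](C)(CO)[C@@H]2CCC1=O | intermediate
17 | 18-OTBS β-keto ester | COC(=O)[C@@H]1[C@@]2(C)CCC[C@@](C)(CO[Si](C)(C)C(C)(C)C)[C@@H]2CCC1=O | intermediate
18 | sodium enolate of 17 | [Na+].COC(=O)C=1[C@@]2(C)CCC[C@@](C)(CO[Si](C)(C)C(C)(C)C)[C@@H]2CCC=1[O-] | intermediate
19 | Δ8(9) enol triflate | COC(=O)C=1[C@@]2(C)CCC[C@@](C)(CO[Si](C)(C)C(C)(C)C)[C@@H]2CCC=1OS(=O)(=O)C(F)(F)F | intermediate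
20 | 8-methyl Δ8(9) conjugated ester | COC(=O)C=1[C@@]2(C)CCC[C@@](C)(CO[Si](C)(C)C(C)(C)C)[C@@H]2CCC=1C | intermediate
21 | lithium dienolate of 20 | [Li+].COC([O-])=C1[C@@]2(C)CCC[C@@](C)(CO[Si](C)(C)C(C)(C)C)[C@@H]2CC=C1C | intermediate
22 | Δ7 ester (9α-H) | COC(=O)[C@@H]1[C@@]2(C)CCC[C@@](C)(CO[Si](C)(C)C(C)(C)C)[C@@H]2CC=C1C | intermediate
23 | Δ7 C11 alcohol | OC[C@@H]1[C@@]2(C)CCC[C@@](C)(CO[Si](C)(C)C(C)(C)C)[C@@H]2CC=C1C | intermediate
24 | Δ7 C11 pivalate | CC(C)(C)C(=O)OC[C@@H]1[C@@]2(C)CCC[C@@](C)(CO[Si](C)(C)C(C)(C)C)[C@@H]2CC=C1C | intermediate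
25 | 7-en-6-one | CC(C)(C)C(=O)OC[C@@H]1[C@@]2(C)CCC[C@@](C)(CO[Si](C)(C)C(C)(C)C)[C@@H]2C(=O)C=C1C | intermediate
26 | 7α,8α-epoxy-6-ketone | CC(C)(C)C(=O)OC[C@@H]1[C@@]2(C)CCC[C@@](C)(CO[Si](C)(C)C(C)(C)C)[C@@H]2C(=O)[C@H]3O[C@]31C | intermediate
27 | 8α-hydroxy-6-ketone | CC(C)(C)C(=O)OC[C@@H]1[C@@]2(C)CCC[C@@](C)(CO[Si](C)(C)C(C)(C)C)[C@@H]2C(=O)C[C@@]1(C)O | intermediate
28 | 6α,8α-diol | CC(C)(C)C(=O)OC[C@@H]1[C@@]2(C)CCC[C@@](C)(CO[Si](C)(C)C(C)(C)C)[C@@H]2[C@@H](O)C[C@@]1(C)O | intermediate
29 | 6,8-bis-TES ether pivalate | CC(C)(C)C(=O)OC[C@@H]1[C@@]2(C)CCC[C@@](C)(CO[Si](C)(C)C(C)(C)C)[C@@H]2[C@@H](O[Si](CC)(CC)CC)C[C@@]1(C)O[Si](CC)(CC)CC | intermediate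
30 | C11 alcohol, trisilyl ether | OC[C@@H]1[C@@]2(C)CCC[C@@](C)(CO[Si](C)(C)C(C)(C)C)[C@@H]2[C@@H](O[Si](CC)(CC)CC)C[C@@]1(C)O[Si](CC)(CC)CC | intermediate
31 | C11 aldehyde | O=C[C@@H]1[C@@]2(C)CCC[C@@](C)(CO[Si](C)(C)C(C)(C)C)[C@@H]2[C@@H](O[Si](CC)(CC)CC)C[C@@]1(C)O[Si](CC)(CC)CC | intermediate
32 | C9β-vinyl decalin | C=C[C@@H]1[C@@]2(C)CCC[C@@](C)(CO[Si](C)(C)C(C)(C)C)[C@@H]2[C@@H](O[Si](CC)(CC)CC)C[C@@]1(C)O[Si](CC)(CC)CC | intermediate
33 | diethyl L-tartrate acetonide | CCOC(=O)[C@@H]1OC(C)(C)O[C@H]1C(=O)OCC | intermediate
34 | bis-Weinreb amide | CON(C)C(=O)[C@@H]1OC(C)(C)O[C@H]1C(=O)N(C)OC | intermediate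
35 | methyl ketone Weinreb amide | CC(=O)[C@@H]1OC(C)(C)O[C@H]1C(=O)N(C)OC | intermediate
36 | potassium enolate of 35 | [K+].C=C([O-])[C@@H]1OC(C)(C)O[C@H]1C(=O)N(C)OC | intermediate
37 | enol triflate Weinreb amide | C=C(OS(=O)(=O)C(F)(F)F)[C@@H]1OC(C)(C)O[C@H]1C(=O)N(C)OC | intermediate
38 | enol triflate isopropenyl ketone | C=C(OS(=O)(=O)C(F)(F)F)[C@@H]1OC(C)(C)O[C@H]1C(=O)C(C)=C | intermediate
39 | (16R)-allylic alcohol | C=C(OS(=O)(=O)C(F)(F)F)[C@@H]1OC(C)(C)O[C@H]1[C@H](O)C(C)=C | intermediate
40 | C16 acrylate | C=C(OS(=O)(=O)C(F)(F)F)[C@@H]1OC(C)(C)O[C@H]1[C@H](OC(=O)C=C)C(C)=C | intermediate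
41 | butenolide enol triflate | C=C(OS(=O)(=O)C(F)(F)F)[C@@H]1OC(C)(C)O[C@H]1[C@@H]3OC(=O)C=C3C | intermediate
42 | B-(C12-alkyl)-9-BBN from 32 | C(C[C@@H]1[C@@]2(C)CCC[C@@](C)(CO[Si](C)(C)C(C)(C)C)[C@@H]2[C@@H](O[Si](CC)(CC)CC)C[C@@]1(C)O[Si](CC)(CC)CC)B1C2CCCC1CCC2 | intermediate
43 | fully protected target | C=C(CC[C@@H]1[C@@]2(C)CCC[C@@](C)(CO[Si](C)(C)C(C)(C)C)[C@@H]2[C@@H](O[Si](CC)(CC)CC)C[C@@]1(C)O[Si](CC)(CC)CC)[C@@H]1OC(C)(C)O[C@H]1[C@@H]3OC(=O)C=C3C | intermediate
44 | CNP0301623.1 | C=C(CC[C@@H]1[C@@]2(C)CCC[C@@](C)(CO)[C@@H]2[C@@H](O)C[C@@]1(C)O)[C@H](O)[C@@H](O)[C@@H]1OC(=O)C=C1C | target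

**Totals**

Total step count: 34.
Longest linear sequence: 26 steps (steps 1–24, 33 and 34, from geranyl acetate). Fragment 2 takes 8 steps (25–32) from diethyl L-tartrate.

**Steps most likely to fail**

Step 7.
- **Risk:** The cascade may stall after ring A through loss of a proton from C10, or through capture of C10 by the C3 aluminium alkoxide or by the enol oxygen. The oxirane may also collapse by a 1,2-hydride shift. Both are possible because the ether oxygen slows ionisation at C4 and the chelated β-keto ester is only a moderate carbon nucleophile.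
- **Fallback:** This sets out from 11 and replaces the free β-keto ester by a pre-formed, neutral and more nucleophilic terminator. NaH and then TBSCl in THF at 0 °C give the (Z)-β-silyloxy enoate F1. This no longer consumes Lewis acid by chelation, so about one equivalent of MeAlCl2 in CH2Cl2 at −94 °C should suffice (silyl enol ether terminated epoxy-polyene cyclisation). The silyl group leaves from the oxocarbenium ion formed at C8, and an acidic aqueous work-up comes back to the route at 13.

Step 14.
- **Risk:** Deprotonation of 20 may occur at the C17 methyl, which lies cis to the ester, instead of at C7. The quench may also protonate at the γ-position. Either process would return exocyclic or conjugated isomers.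
- **Fallback:** This sets out from 17 and avoids the extended enolate altogether.
  - LiAlH4 in Et2O reduces ester and ketone to the 8,11-diol F2 (both C8 epimers serve).
  - PivCl/pyridine at −20 °C acylates only the primary hydroxyl to give the hydroxy pivalate F3.
  - n-Pr4N[RuO4]/NMO restores the ketone in the 8-oxo pivalate F4.
  - KHMDS and PhNTf2 at −78 °C enolise kinetically toward the unhindered C7 methylene to give the Δ7 enol triflate F5, with C9 untouched.
  - MeMgBr with Fe(acac)3 places C17 and comes back to the route at 24.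

Step 33.
- **Risk:** Carbonate in wet DMF may epimerise C16 or start elimination through the γ-deprotonated butenolide, and transmetalation of the hindered borane may be slow enough for this to compete.
- **Fallback:** This changes the order of events so that no lactone meets the base.
  - It sets out from 39, which is coupled with borane 42 under the same palladium catalysis to give the coupled allylic alcohol F6.
  - Acryloyl chloride/i-Pr2NEt esterifies its only free hydroxyl to give the coupled acrylate F7.
  - Ring-closing metathesis with the second-generation Grubbs catalyst, in which the hindered C13 methylene next to the dioxolane is expected to stay out, closes the butenolide and comes back to the route at 43.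

**Further compounds**

F1 | step 7 | methyl (2Z,6E)-9-[(2S,3S)-3-(benzyloxymethyl)-3-methyloxiran-2-yl]-3-(tert-butyldimethylsilyloxy)-7-methylnona-2,6-dienoate | COC(=O)/C=C(\O[Si](C)(C)C(C)(C)C)CC/C=C(\C)CC[C@@H]1O[C@@]1(C)COCc1ccccc1
F2 | step 14 | 8,11-diol with 18-OTBS (C8 epimers) | OC[C@@H]1[C@@]2(C)CCC[C@@](C)(CO[Si](C)(C)C(C)(C)C)[C@@H]2CCC1O
F3 | step 14 | 8-hydroxy C11 pivalate (C8 epimers) | CC(C)(C)C(=O)OC[C@@H]1[C@@]2(C)CCC[C@@](C)(CO[Si](C)(C)C(C)(C)C)[C@@H]2CCC1O
F4 | step 14 | 8-oxo C11 pivalate | CC(C)(C)C(=O)OC[C@@H]1[C@@]2(C)CCC[C@@](C)(CO[Si](C)(C)C(C)(C)C)[C@@H]2CCC1=O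
F5 | step 14 | Δ7 enol triflate C11 pivalate | CC(C)(C)C(=O)OC[C@@H]1[C@@]2(C)CCC[C@@](C)(CO[Si](C)(C)C(C)(C)C)[C@@H]2CC=C1OS(=O)(=O)C(F)(F)F
F6 | step 33 | coupled (16R)-allylic alcohol | C=C(CC[C@@H]1[C@@]2(C)CCC[C@@](C)(CO[Si](C)(C)C(C)(C)C)[C@@H]2[C@@H](O[Si](CC)(CC)CC)C[C@@]1(C)O[Si](CC)(CC)CC)[C@@H]1OC(C)(C)O[C@H]1[C@H](O)C(C)=C
F7 | step 33 | coupled C16 acrylate | C=C(CC[C@@H]1[C@@]2(C)CCC[C@@](C)(CO[Si](C)(C)C(C)(C)C)[C@@H]2[C@@H](O[Si](CC)(CC)CC)C[C@@]1(C)O[Si](CC)(CC)CC)[C@@H]1OC(C)(C)O[C@H]1[C@H](OC(=O)C=C)C(C)=C
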